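**Plan**
- The target is a (2R,3R)-trans-3-methoxyflavanone. In ring C, C3 (the OMe carbon) and C4 (the ketone carbon on ring A) are adjacent oxygen-bearing carbons that can both be aldehyde carbons, so their bond can be made by reductive carbonyl coupling.
- Retrosynthetic cuts, in order: the O-protecting groups and the 3-O-methyl group; C3–C4 (pinacol); the C2–O1 aryl ether (Mitsunobu); the formyl C–C4a bond of ring A and the aryl–C2 bond of ring B.
- Forward: ring A salicylaldehyde 5 (three steps from syringaldehyde) and ring B (S)-mandelate 9 (two steps from aryl bromide 6) are joined through O1–C2. The ester and aldehyde are adjusted to dialdehyde 12, SmI2 closes ring C, and C4 oxidation, 3-O-methylation and deprotection finish the route.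
- Stereochemistry: C2 comes from catalyst-controlled transfer hydrogenation (S) and is inverted to R in the Mitsunobu step. C3 is set trans to the C2 aryl group in the ring closure. The C4 carbinol is transient.

Key step: step 9

Remark: flavanone numbering is used (O1, C2, C3, C4, C4a, C5–C8, C8a; ring B primed); aryl bromide 6 is taken as a catalogue compound (otherwise one benzylation from 5-bromo-2-methoxyphenol).

**Route**

Step 1
Reactants: 1 syringaldehyde
Product: 2 4-(benzyloxy)-3,5-dimethoxybenzaldehyde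
Conditions: BnBr, K2CO3, DMF, 20 °C
Reagents that add atoms: benzyl bromide, BrCc1ccccc1
Why: Williamson etherification of the only phenol, with the aldehyde and methyl ethers inert to carbonate and benzyl bromide.

Step 2
Reactants: 2 4-(benzyloxy)-3,5-dimethoxybenzaldehyde
Product: 4 4-(benzyloxy)-3,5-dimethoxyphenol, via aryl formate 3 (not isolated)
Conditions: mCPBA, CH2Cl2, 0 → 20 °C; then K2CO3 (cat.), MeOH, 20 °C
Reagents that add atoms: mCPBA, O=C(OO)c1cccc(Cl)c1
Why: Dakin-type Baeyer–Villiger oxidation in which the electron-rich aryl group migrates to give the formate, which is methanolysed in the same flask without touching the benzyl or methyl ethers.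

Step 3
Reactants: 4 4-(benzyloxy)-3,5-dimethoxyphenol
Product: 5 3-(benzyloxy)-6-hydroxy-2,4-dimethoxybenzaldehyde
Conditions: MgCl2, Et3N, (CH2O)n, MeCN, reflux
Reagents that add atoms: paraformaldehyde (as formaldehyde), C=O
Why: Casnati–Skattebøl magnesium-mediated ortho-formylation delivers formaldehyde only ortho to the phenoxide, and the two ortho positions of 4 are equivalent by symmetry, so a single salicylaldehyde should result.

Step 4
Reactants: 6 2-(benzyloxy)-4-bromo-1-methoxybenzene
Product: 8 methyl 2-[3-(benzyloxy)-4-methoxyphenyl]-2-oxoacetate, via arylmagnesium bromide 7 (not isolated)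
Conditions: Mg, THF, 40 °C; then added to (CO2Me)2 (3 equiv), THF, −78 °C
Reagents that add atoms: dimethyl oxalate, COC(=O)C(=O)OC
Why: Grignard acylation with inverse addition to excess oxalate at low temperature stops at the α-keto ester because the tetrahedral magnesium alkoxide persists until work-up.

Step 5
Reactants: 8 methyl 2-[3-(benzyloxy)-4-methoxyphenyl]-2-oxoacetate
Product: 9 methyl (2S)-2-[3-(benzyloxy)-4-methoxyphenyl]-2-hydroxyacetate
Conditions: RuCl(p-cymene)[(R,R)-TsDPEN] (1 mol %), HCO2H–Et3N (5:2), DMF, 25 °C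
Reagents that add atoms: none
Why: Noyori asymmetric transfer hydrogenation of an aryl α-keto ester, in which the aryl CH–π contact with the cymene ligand fixes the hydride face so that the (R,R)-ligand is expected to give the S carbinol that later becomes C2.

Step 6
Reactants: 5 3-(benzyloxy)-6-hydroxy-2,4-dimethoxybenzaldehyde; 9 methyl (2S)-2-[3-(benzyloxy)-4-methoxyphenyl]-2-hydroxyacetate
Product: 10 methyl (2R)-2-[3-(benzyloxy)-4-methoxyphenyl]-2-[4-(benzyloxy)-2-formyl-3,5-dimethoxyphenoxy]acetate
Conditions: PPh3, DIAD, toluene, 0 → 20 °C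
Reagents that add atoms: none
Why: Mitsunobu etherification with SN2 inversion (S to R), in which the α-ester group suppresses ionisation of the otherwise cation-prone 4-methoxybenzylic carbinol and the acidic salicylaldehyde phenol serves as pronucleophile.

Step 7
Reactants: 10 methyl (2R)-2-[3-(benzyloxy)-4-methoxyphenyl]-2-[4-(benzyloxy)-2-formyl-3,5-dimethoxyphenoxy]acetate
Product: 11 (2R)-2-[3-(benzyloxy)-4-methoxyphenyl]-2-[4-(benzyloxy)-2-(hydroxymethyl)-3,5-dimethoxyphenoxy]ethan-1-ol
Conditions: i-Bu2AlH (5 equiv), CH2Cl2, −78 → 0 °C; aq. KNaC4H4O6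
Reagents that add atoms: none
Why: Hydride reduction of ester and aldehyde to the diol under cold, non-basic conditions leaves the acidic α-aryl α-aryloxy centre unenolised, and the neutral tartrate work-up spares the acid-sensitive electron-rich benzylic alcohol.

Step 8
Reactants: 11 (2R)-2-[3-(benzyloxy)-4-methoxyphenyl]-2-[4-(benzyloxy)-2-(hydroxymethyl)-3,5-dimethoxyphenoxy]ethan-1-ol
Product: 12 3-(benzyloxy)-6-{(1R)-1-[3-(benzyloxy)-4-methoxyphenyl]-2-oxoethoxy}-2,4-dimethoxybenzaldehyde
Conditions: Dess–Martin periodinane (3 equiv), NaHCO3, CH2Cl2, 0 °C; cold aq. Na2S2O3/NaHCO3 wash; used crude at once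
Reagents that add atoms: none
Why: Double Dess–Martin oxidation under buffered conditions, as used for configurationally labile O-protected mandelaldehydes, should give the dialdehyde without enolisation at C2, and the thiosulfate wash removes iodine oxidants that would consume SmI2.

Step 9
Reactants: 12 3-(benzyloxy)-6-{(1R)-1-[3-(benzyloxy)-4-methoxyphenyl]-2-oxoethoxy}-2,4-dimethoxybenzaldehyde
Product: 13 (2R,3S,4S)-6-(benzyloxy)-2-[3-(benzyloxy)-4-methoxyphenyl]-5,7-dimethoxy-3,4-dihydro-2H-chromene-3,4-diol (2,3-trans, 3,4-cis)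
Conditions: 12 added slowly to SmI2 (2.5 equiv), THF (0.01 M), −78 → −20 °C; aq. NaHCO3
Reagents that add atoms: none
Why: Single-electron transfer from divalent samarium to the conjugated aryl aldehyde gives a samarium-bound ketyl at C4 that adds to the pendant aliphatic aldehyde carbon C3, and a second electron reduces the resulting alkoxy radical to the samarium diolate, which is protonated on work-up. This is the SmI2-mediated intramolecular pinacol coupling of dialdehydes, known to give cyclic cis-diols. Ring C closes in a 6-exo-trig mode (C4 radical onto the exocyclic C3=O). The 3,4-cis relation should follow from both oxygens being held on one trivalent samarium centre in the bond-forming transition state, and the C3 configuration (S, trans to the C2 aryl group) from a half-chair in which the existing C2 aryl group is pseudo-equatorial and the aldehyde oxygen points away from it, the usual anti placement of a new pinacol hydroxyl next to an α-substituent. The step needs ketyl formation and cyclisation to outrun reductive scission of the α-aryloxy C–O bond and enolisation at C2; conjugation of the aryl aldehyde, the absence of HMPA and base, and cold addition of freshly made 12 to excess SmI2 should secure this, and either ketyl would form the same C3–C4 bond. Only the C2/C3 relation is carried forward, since C4 is oxidised in step 10.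

Step 10
Reactants: 13 (2R,3S,4S)-6-(benzyloxy)-2-[3-(benzyloxy)-4-methoxyphenyl]-5,7-dimethoxy-3,4-dihydro-2H-chromene-3,4-diol
Product: 14 (2R,3R)-6-(benzyloxy)-2-[3-(benzyloxy)-4-methoxyphenyl]-3-hydroxy-5,7-dimethoxy-2,3-dihydro-4H-chromen-4-one
Conditions: DDQ (1.3 equiv), 1,4-dioxane, 20 °C
Reagents that add atoms: none
Why: DDQ benzylic oxidation by hydride abstraction from C4–H, activated by the tetra-oxygenated ring A, leaves the non-benzylic C3 carbinol, C2 and the aryl benzyl ethers untouched and avoids the glycol cleavage that MnO2 can cause with cis-diols.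

Step 11
Reactants: 14 (2R,3R)-6-(benzyloxy)-2-[3-(benzyloxy)-4-methoxyphenyl]-3-hydroxy-5,7-dimethoxy-2,3-dihydro-4H-chromen-4-one
Product: 15 (2R,3R)-6-(benzyloxy)-2-[3-(benzyloxy)-4-methoxyphenyl]-3,5,7-trimethoxy-2,3-dihydro-4H-chromen-4-one
Conditions: Ag2O, MeI, 4 Å molecular sieves, CH2Cl2, 20 °C, dark
Reagents that add atoms: iodomethane, CI
Why: Purdie methylation of the only free hydroxyl under essentially neutral conditions avoids enolate formation and hence C3 epimerisation or retro-oxa-Michael opening of ring C.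

Step 12
Reactants: 15 (2R,3R)-6-(benzyloxy)-2-[3-(benzyloxy)-4-methoxyphenyl]-3,5,7-trimethoxy-2,3-dihydro-4H-chromen-4-one
Product: 16 (2R,3R)-5,6-dihydroxy-2-(3-hydroxy-4-methoxyphenyl)-3,7-dimethoxy-2,3-dihydro-4H-chromen-4-one (CNP0393633.1)
Conditions: BCl3 (6 equiv), pentamethylbenzene (6 equiv), CH2Cl2, −78 → 0 °C; MeOH, aq. NaHCO3
Reagents that add atoms: none
Why: BCl3 cleaves the two aryl benzyl ethers at low temperature (pentamethylbenzene traps the benzyl cations) and, through the six-membered boron chelate with the C4 carbonyl, only the peri 5-methoxy group, so the 7-, 4'- and aliphatic 3-methoxy groups and both stereocentres should persist.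

**Compound list**
1 | syringaldehyde (4-hydroxy-3,5-dimethoxybenzaldehyde) | COc1cc(C=O)cc(OC)c1O | starting material
2 | 4-(benzyloxy)-3,5-dimethoxybenzaldehyde | COc1cc(C=O)cc(OC)c1OCc1ccccc1 | intermediate
3 | 4-(benzyloxy)-3,5-dimethoxyphenyl formate | COc1cc(OC=O)cc(OC)c1OCc1ccccc1 | intermediate (not isolated)
4 | 4-(benzyloxy)-3,5-dimethoxyphenol | COc1cc(O)cc(OC)c1OCc1ccccc1 | intermediate
5 | 3-(benzyloxy)-6-hydroxy-2,4-dimethoxybenzaldehyde | COc1cc(O)c(C=O)c(OC)c1OCc1ccccc1 | intermediate
6 | 2-(benzyloxy)-4-bromo-1-methoxybenzene | COc1ccc(Br)cc1OCc1ccccc1 | starting material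
7 | [3-(benzyloxy)-4-methoxyphenyl]magnesium bromide | COc1ccc([Mg]Br)cc1OCc1ccccc1 | intermediate (not isolated)
8 | methyl 2-[3-(benzyloxy)-4-methoxyphenyl]-2-oxoacetate | COC(=O)C(=O)c1ccc(OC)c(OCc2ccccc2)c1 | intermediate
9 | methyl (2S)-2-[3-(benzyloxy)-4-methoxyphenyl]-2-hydroxyacetate | COC(=O)[C@@H](O)c1ccc(OC)c(OCc2ccccc2)c1 | intermediate
10 | methyl (2R)-2-[3-(benzyloxy)-4-methoxyphenyl]-2-[4-(benzyloxy)-2-formyl-3,5-dimethoxyphenoxy]acetate | COC(=O)[C@H](Oc1cc(OC)c(OCc2ccccc2)c(OC)c1C=O)c1ccc(OC)c(OCc2ccccc2)c1 | intermediate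
11 | (2R)-2-[3-(benzyloxy)-4-methoxyphenyl]-2-[4-(benzyloxy)-2-(hydroxymethyl)-3,5-dimethoxyphenoxy]ethan-1-ol | OC[C@H](Oc1cc(OC)c(OCc2ccccc2)c(OC)c1CO)c1ccc(OC)c(OCc2ccccc2)c1 | intermediate
12 | 3-(benzyloxy)-6-{(1R)-1-[3-(benzyloxy)-4-methoxyphenyl]-2-oxoethoxy}-2,4-dimethoxybenzaldehyde | O=C[C@H](Oc1cc(OC)c(OCc2ccccc2)c(OC)c1C=O)c1ccc(OC)c(OCc2ccccc2)c1 | intermediate
13 | (2R,3S,4S)-6-(benzyloxy)-2-[3-(benzyloxy)-4-methoxyphenyl]-5,7-dimethoxy-3,4-dihydro-2H-chromene-3,4-diol | COc1ccc([C@H]2Oc3cc(OC)c(OCc4ccccc4)c(OC)c3[C@H](O)[C@@H]2O)cc1OCc1ccccc1 | intermediate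
14 | (2R,3R)-6-(benzyloxy)-2-[3-(benzyloxy)-4-methoxyphenyl]-3-hydroxy-5,7-dimethoxy-2,3-dihydro-4H-chromen-4-one | COc1ccc([C@H]2Oc3cc(OC)c(OCc4ccccc4)c(OC)c3C(=O)[C@@H]2O)cc1OCc1ccccc1 | intermediate
15 | (2R,3R)-6-(benzyloxy)-2-[3-(benzyloxy)-4-methoxyphenyl]-3,5,7-trimethoxy-2,3-dihydro-4H-chromen-4-one | COc1ccc([C@H]2Oc3cc(OC)c(OCc4ccccc4)c(OC)c3C(=O)[C@@H]2OC)cc1OCc1ccccc1 | intermediate
16 | (2R,3R)-5,6-dihydroxy-2-(3-hydroxy-4-methoxyphenyl)-3,7-dimethoxy-2,3-dihydro-4H-chromen-4-one | COc1ccc([C@H]2Oc3cc(OC)c(O)c(O)c3C(=O)[C@@H]2OC)cc1O | target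

**Step count and risks**

Total steps: 12. Longest linear sequence: 10 steps (steps 1–3 and 6–12).

Step 9. What may go wrong: poor facial selectivity at the C3 aldehyde giving the 2,3-cis diol, reductive scission of the α-aryloxy C–O bond by a second electron transfer, or erosion of the C2 configuration of 12 before it is trapped. The fallback is the chalcone epoxide route to trans-3-hydroxyflavanones, which sets out from phenol 4 and returns at 14.
- Ortho-acetylation of 4 (AcOH, BF3·OEt2, 80 °C; both ortho sites are equivalent) would give 1-[3-(benzyloxy)-6-hydroxy-2,4-dimethoxyphenyl]ethan-1-one F1.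
- The phenol of F1 would be masked (NaH, MOMCl, DMF) as 1-[3-(benzyloxy)-2,4-dimethoxy-6-(methoxymethoxy)phenyl]ethan-1-one F2.
- Claisen–Schmidt condensation of F2 with commercial 3-(benzyloxy)-4-methoxybenzaldehyde (KOH, EtOH) would give (2E)-1-[3-(benzyloxy)-2,4-dimethoxy-6-(methoxymethoxy)phenyl]-3-[3-(benzyloxy)-4-methoxyphenyl]prop-2-en-1-one F3.
- Juliá–Colonna epoxidation (poly-L-leucine, urea–H2O2, DBU, THF) would give [3-(benzyloxy)-2,4-dimethoxy-6-(methoxymethoxy)phenyl]{(2R,3S)-3-[3-(benzyloxy)-4-methoxyphenyl]oxiran-2-yl}methanone F4.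
- HCl in MeOH would remove the MOM group and let the phenol open the epoxide at the benzylic carbon with inversion (6-endo) to give 14. C3 keeps the configuration of the epoxide α-carbon and C2 ends trans to it.

Step 6. What may go wrong: slow displacement at a hindered carbinol by a hindered, internally hydrogen-bonded phenol, which would let betaine-mediated enolisation of the product ester erode yield and enantiomeric purity. The fallback sets out from 4 and 9 and returns at 10, with the ether formed before the formyl group is introduced.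
- Mitsunobu coupling of the unhindered phenol 4 with 9 (PPh3, DIAD, toluene) would give methyl (2R)-2-[3-(benzyloxy)-4-methoxyphenyl]-2-[4-(benzyloxy)-3,5-dimethoxyphenoxy]acetate F5.
- Vilsmeier–Haack formylation of F5 (POCl3, DMF, 0 → 40 °C; aq. NaOAc) would give 10. The two positions ortho to the ether oxygen on the tetra-oxygenated ring are equivalent and far more reactive than ring B.

Step 12. What may go wrong: Lewis-acid-induced ionisation of the benzylic C2–O1 bond (ring opening and C2 epimerisation) or over-demethylation during the combined cleavage. The fallback sets out from 15 and returns at 16, separating the two deprotections.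
- Neutral hydrogenolysis (H2, Pd/C, EtOAc) would remove both benzyl groups to give (2R,3R)-6-hydroxy-2-(3-hydroxy-4-methoxyphenyl)-3,5,7-trimethoxy-2,3-dihydro-4H-chromen-4-one F6.
- Chelation-controlled demethylation of the peri 5-methoxy group of F6 with the milder MgI2·OEt2 (THF, 50 °C) would give 16.

**Further compounds**
F1 | step 9 | 1-[3-(benzyloxy)-6-hydroxy-2,4-dimethoxyphenyl]ethan-1-one | CC(=O)c1c(O)cc(OC)c(OCc2ccccc2)c1OC
F2 | step 9 | 1-[3-(benzyloxy)-2,4-dimethoxy-6-(methoxymethoxy)phenyl]ethan-1-one | CC(=O)c1c(OCOC)cc(OC)c(OCc2ccccc2)c1OC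
F3 | step 9 | (2E)-1-[3-(benzyloxy)-2,4-dimethoxy-6-(methoxymethoxy)phenyl]-3-[3-(benzyloxy)-4-methoxyphenyl]prop-2-en-1-one | COCOc1cc(OC)c(OCc2ccccc2)c(OC)c1C(=O)/C=C/c1ccc(OC)c(OCc2ccccc2)c1
F4 | step 9 | [3-(benzyloxy)-2,4-dimethoxy-6-(methoxymethoxy)phenyl]{(2R,3S)-3-[3-(benzyloxy)-4-methoxyphenyl]oxiran-2-yl}methanone | COCOc1cc(OC)c(OCc2ccccc2)c(OC)c1C(=O)[C@@H]1O[C@H]1c1ccc(OC)c(OCc2ccccc2)c1
F5 | step 6 | methyl (2R)-2-[3-(benzyloxy)-4-methoxyphenyl]-2-[4-(benzyloxy)-3,5-dimethoxyphenoxy]acetate | COC(=O)[C@H](Oc1cc(OC)c(OCc2ccccc2)c(OC)c1)c1ccc(OC)c(OCc2ccccc2)c1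
F6 | step 12 | (2R,3R)-6-hydroxy-2-(3-hydroxy-4-methoxyphenyl)-3,5,7-trimethoxy-2,3-dihydro-4H-chromen-4-one | COc1ccc([C@H]2Oc3cc(OC)c(O)c(OC)c3C(=O)[C@@H]2OC)cc1O
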